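The target is cut at the two bonds joining each CH(4-hydroxyphenyl) carbon to C2 of a 3,5-dihydroxyphenyl ring, the bonds that complete both eight-membered carbocycles. Each methine sits para to the hydroxyl of its own 4-hydroxyphenyl ring, so it can be unmasked as the exocyclic carbon of a para-quinone methide, and the ring carbon it joins is ortho and para to oxygen. The two methines are also the stereocentres that make an otherwise centrosymmetric framework chiral. One chiral-acid-catalysed operation on a meso bis(quinone methide) therefore forms both bonds, both rings and both stereocentres. Its stable precursor is a meso 1,4-bis(4-hydroxyphenyl)butane-1,4-diol carrying two mirror-image dihydrobenzofurans, with bromine on the competing ring carbons.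

Key step: step 10

Remark (names): ring C is the benzo ring of each dihydrobenzofuran, ring B is the 3,5-dimethoxyphenyl ring on furan C3, and the two CH carbons of the butane chain that carry the benzofurans are the central carbons.

Remark (selectivity): each methide carbon can be reached by three oxygen-activated positions, namely C5 of the neighbouring benzofuran (five-membered ring, an indane), ring B of its own half (seven-membered ring) and ring B of the other half (eight-membered ring, the one required). The precursor is therefore built with bromine at benzofuran C5 and with the central configuration that turns each methide arm away from its own ring B.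

Remark (catalyst): whichever antipode of the phosphoric acid gives the (R,R) methines is used.

Step 1
Reactants: 1 methyl 2-(3,5-dimethoxyphenyl)acetate (2 equiv)
Product: 2 dimethyl (2R,3S)-2,3-bis(3,5-dimethoxyphenyl)butanedioate (meso)
Conditions: LiN(iPr)2, THF, −78 °C; I2 (0.5 equiv), −78 to 0 °C; then NaOMe (cat.), MeOH, 50 °C, crystallise
Reagents that add atoms: none
Why: Oxidative homocoupling of the lithium ester enolate with I2 (the α-iodo ester formed first is alkylated by a second enolate); both new stereocentres remain epimerisable α to the esters, so catalytic NaOMe equilibrates the dl and meso diesters while the meso isomer, expected to be the less soluble, crystallises.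

Step 2
Reactants: 2 dimethyl (2R,3S)-2,3-bis(3,5-dimethoxyphenyl)butanedioate; 3 3,5-dimethoxybenzoyl chloride (2.5 equiv)
Product: 5 dimethyl (2R,3S)-2,3-bis[2-(3,5-dimethoxybenzoyl)-3-hydroxy-5-methoxyphenyl]butanedioate (meso), via bis-ketone 4 (not isolated)
Conditions: AlCl3 (6 equiv), CH2Cl2, 0 to 25 °C; aq. HCl
Reagents that add atoms: none
Why: Friedel–Crafts acylation enters each resorcinol diether ring para to one methoxy group and ortho to the benzylic carbon (the carbon between the two methoxy groups is the least reactive, and the first acyl group deactivates its own ring so the second goes to the other ring), after which excess AlCl3 cleaves only the methoxy group chelated to the new ketone; no stereocentre is touched and the acid medium does not epimerise the α-aryl esters.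

Step 3
Reactants: 5 dimethyl (2R,3S)-2,3-bis[2-(3,5-dimethoxybenzoyl)-3-hydroxy-5-methoxyphenyl]butanedioate
Product: 7 (4R,4'S)-1,1'-bis(3,5-dimethoxyphenyl)-8,8'-dihydroxy-6,6'-dimethoxy-4,4'-biisochromane-3,3'-dione (epimers at C1 and C1'), via bis-benzhydrol 6 (not isolated)
Conditions: NaBH4, THF–MeOH, 0 to 25 °C; then TsOH·H2O (cat.), PhMe, 40 °C
Reagents that add atoms: none
Why: Chemoselective NaBH4 reduction of the diaryl ketones in the presence of the esters, followed by acid-catalysed lactonisation of each benzhydrol onto the neighbouring ester to a six-membered lactone whose carboxylate is the leaving group for step 5; the carbinol centres form without control and are erased in step 5.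

Step 4
Reactants: 8 (4-methoxyphenyl)methanol; 9 tetrahydrothiophene
Product: 10 1-[(4-methoxyphenyl)methyl]thiolan-1-ium tetrafluoroborate
Conditions: HBF4·OEt2, CH2Cl2, 0 to 25 °C; precipitate with Et2O
Reagents that add atoms: tetrafluoroboric acid (diethyl ether complex), [H+].F[B-](F)(F)F
Why: SN1 alkylation of the sulfide by the 4-methoxybenzyl cation released from the alcohol by the strong acid, the non-nucleophilic BF4 counter-ion keeping the sulfonium salt from reverting.

Step 5
Reactants: 7 (4R,4'S)-bis-lactone; 10 1-[(4-methoxyphenyl)methyl]thiolan-1-ium tetrafluoroborate (2.6 equiv)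
Product: 12 (2R,3S)-2-[(2S,3S)-3-(3,5-dimethoxyphenyl)-6-methoxy-2-(4-methoxyphenyl)-2,3-dihydro-1-benzofuran-4-yl]-3-[(2R,3R)-3-(3,5-dimethoxyphenyl)-6-methoxy-2-(4-methoxyphenyl)-2,3-dihydro-1-benzofuran-4-yl]butanedioic acid (meso), via bis(ortho-quinone methide) 11 (not isolated)
Conditions: Cs2CO3 (6 equiv), MeCN, 0 to 25 °C; aq. HCl to pH 3
Reagents that add atoms: none
Why: Formal [4+1] annulation of an ortho-quinone methide with a sulfonium ylide, in which phenoxide formation expels the lactone carboxylate, A(1,3) strain is expected to hold the central C–H in the arene plane beside the methide carbon so that the ylide made from 10 adds to the methide face flanked by the small carboxylate and not by the bulky CH(aryl) branch (this sets C3 relative to the central carbon and, by symmetry, gives the meso product), and phenoxide SN2 displacement of tetrahydrothiophene through the anti betaine sets C2 trans to C3.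

Step 6
Reactants: 12 meso diacid
Product: 13 (2R,3S)-2,3-bis(dihydrobenzofuran-4-yl)butane-1,4-diol, aryl groups and configuration as in 12 (meso)
Conditions: LiAlH4, THF, 0 to 60 °C; aq. NaOH work-up
Reagents that add atoms: none
Why: LiAlH4 reduction of the carboxylic acids to primary alcohols, which leaves the four furan stereocentres untouched and removes the acidity of the central C–H bonds.

Step 7
Reactants: 13 meso diol
Product: 14 tetrabromide of 13 with Br at C5 of each benzofuran and at C2 of each 3,5-dimethoxyphenyl ring (meso, configuration as in 13)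
Conditions: NBS (4.1 equiv), CH2Cl2, −78 to 0 °C, dark
Reagents that add atoms: N-bromosuccinimide, O=C1CCC(=O)N1Br
Why: Electrophilic aromatic bromination with NBS, in which each of the four 1,3-dioxygenated rings takes one bromine para to an oxygen (C5 of each benzofuran, the only such site on ring C, and C2 of each ring B) and is thereby deactivated against a second substitution while the mono-oxygenated anisyl rings react far more slowly; the bromine at benzofuran C5 is the blocking group for step 10 and ring B keeps its C6 position free.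

Step 8
Reactants: 14 tetrabromo diol
Product: 15 (2R,3S)-2,3-diarylbutanedial, aryl groups as in 14 (meso)
Conditions: Dess–Martin periodinane (2.5 equiv), NaHCO3, CH2Cl2, 0 to 25 °C; used at once
Reagents that add atoms: none
Why: Dess–Martin oxidation of the primary alcohols under buffered, non-basic conditions, the α-aryl dialdehyde being taken on at once so that the central stereocentres do not enolise.

Step 9
Reactants: 15 meso dialdehyde; 16 (4-bromophenoxy)(tert-butyl)dimethylsilane (3 equiv)
Product: 18 (2R,3S)-1,4-bis(4-hydroxyphenyl)-2,3-diarylbutane-1,4-diol, aryl groups as in 14 (carbinol epimers), via bis-silyl ether 17 (not isolated)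
Conditions: 16, Mg, THF, 25 °C; CeCl3, −78 °C; add 15, −78 °C; aq. NH4Cl; then Bu4NF, AcOH, THF, 0 °C
Reagents that add atoms: none
Why: Grignard 1,2-addition of the aryl nucleophile to the aldehydes at −78 °C in the presence of CeCl3 (addition outruns enolisation and the aryl bromides do not exchange at this temperature), then fluoride cleavage of the aryl silyl ethers buffered with acetic acid; the carbinol centres form as a mixture that is erased in step 10.

Step 10
Reactants: 18 meso bis(4-hydroxybenzylic alcohol)
Product: 20 tetrabromo octamethyl ether of the target with both methine 4-hydroxyphenyl groups free, via meso bis(para-quinone methide) 19 (not isolated)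
Conditions: TRIP [3,3'-bis(2,4,6-triisopropylphenyl)-1,1'-binaphthyl-2,2'-diyl hydrogen phosphate] (20 mol %, enantiomer selected for the (R,R) methines), 4 Å molecular sieves, PhCF3, 0.002 M, 0 to 25 °C
Reagents that add atoms: none
Why: Proposed new method: The chiral phosphoric acid dehydrates both 4-hydroxybenzylic alcohols to the meso bis(para-quinone methide) 19 and stays hydrogen-bonded to a quinone oxygen; C6 of ring B of one half (ortho to one methoxy group, para to the other) then adds to the exocyclic methide carbon of the other half in a 1,6-conjugate Friedel–Crafts reaction, rearomatisation returns the phenol, and the same events follow at the second terminus. The closest known reaction is the chiral phosphoric acid-catalysed 1,6-addition of electron-rich arenes to para-quinone methides generated in situ from 4-hydroxybenzylic alcohols; closing a medium ring this way, and doing so twice on a meso substrate, is new. Each eight-membered ring closes in the 8-exo-trig mode, the methide carbon lying in the new ring and its double-bond partner outside it. The first closure is the desymmetrising event, in which the catalyst chooses one of the two enantiotopic quinone methides and the face of its methide carbon and so sets the first methine; the second methine is set by the same catalyst on the now rigid monocycle and must take the same absolute sense, against the local preference of that half. The step needs ring-size selectivity (eight over five and seven): bromine at benzofuran C5 removes the carbon that would give an indane, the central configuration holds each methide arm on the benzofuran face opposite its own ring B and next to ring B of the other half, and high dilution suppresses oligomers.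

Step 11
Reactants: 20 tetrabromo octamethyl ether
Product: 21 octamethyl ether of the target with the two methine 4-hydroxyphenyl groups free
Conditions: H2 (1 atm), Pd/C (10 wt% palladium on carbon), Et3N, EtOAc–MeOH, 25 °C
Reagents that add atoms: none
Why: Heterogeneous palladium-catalysed hydrogenolysis of the four aryl C–Br bonds, with triethylamine taking up the HBr so that the benzylic C–O bonds of the dihydrobenzofurans are neither ionised nor cleaved; no stereocentre is affected.

Step 12
Reactants: 21 octamethyl ether
Product: 22 CNP0224452.2 (target)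
Conditions: BBr3 (excess), CH2Cl2, −78 to 25 °C; MeOH, then H2O
Reagents that add atoms: none
Why: BBr3 cleavage of all eight aryl methyl ethers by bromide attack on the O-methyl carbon of the boron-complexed ethers, which leaves the aryl–alkyl ether bonds of the dihydrobenzofurans and all eight stereocentres in place.

Compound list

1 | methyl 2-(3,5-dimethoxyphenyl)acetate | COC(=O)Cc1cc(OC)cc(OC)c1 | starting material
2 | dimethyl (2R,3S)-2,3-bis(3,5-dimethoxyphenyl)butanedioate (meso) | COC(=O)[C@@H](c1cc(OC)cc(OC)c1)[C@@H](c1cc(OC)cc(OC)c1)C(=O)OC | intermediate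
3 | 3,5-dimethoxybenzoyl chloride | COc1cc(cc(OC)c1)C(Cl)=O | starting material
4 | dimethyl (2R,3S)-2,3-bis[2-(3,5-dimethoxybenzoyl)-3,5-dimethoxyphenyl]butanedioate (meso bis-ketone) | COC(=O)[C@@H](c1cc(OC)cc(OC)c1C(=O)c1cc(OC)cc(OC)c1)[C@@H](c1cc(OC)cc(OC)c1C(=O)c1cc(OC)cc(OC)c1)C(=O)OC | intermediate
5 | dimethyl (2R,3S)-2,3-bis[2-(3,5-dimethoxybenzoyl)-3-hydroxy-5-methoxyphenyl]butanedioate (meso) | COC(=O)[C@@H](c1cc(OC)cc(O)c1C(=O)c1cc(OC)cc(OC)c1)[C@@H](c1cc(OC)cc(O)c1C(=O)c1cc(OC)cc(OC)c1)C(=O)OC | intermediate
6 | dimethyl (2R,3S)-2,3-bis{2-[(3,5-dimethoxyphenyl)(hydroxy)methyl]-3-hydroxy-5-methoxyphenyl}butanedioate (bis-benzhydrol, carbinol epimers) | COC(=O)[C@@H](c1cc(OC)cc(O)c1C(O)c1cc(OC)cc(OC)c1)[C@@H](c1cc(OC)cc(O)c1C(O)c1cc(OC)cc(OC)c1)C(=O)OC | intermediate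
7 | (4R,4'S)-1,1'-bis(3,5-dimethoxyphenyl)-8,8'-dihydroxy-6,6'-dimethoxy-4,4'-biisochromane-3,3'-dione (bis-lactone, epimers at C1 and C1') | O=C1OC(c2cc(OC)cc(OC)c2)c2c(O)cc(OC)cc2[C@H]1[C@@H]1C(=O)OC(c2cc(OC)cc(OC)c2)c2c(O)cc(OC)cc21 | intermediate
8 | (4-methoxyphenyl)methanol | COc1ccc(CO)cc1 | starting material
9 | tetrahydrothiophene | C1CCSC1 | starting material
10 | 1-[(4-methoxyphenyl)methyl]thiolan-1-ium tetrafluoroborate | COc1ccc(C[S+]2CCCC2)cc1.F[B-](F)(F)F | intermediate
11 | (2R,3S)-2,3-bis{(6Z)-6-[(3,5-dimethoxyphenyl)methylidene]-3-methoxy-5-oxocyclohexa-1,3-dien-1-yl}butanedioic acid (bis(ortho-quinone methide), aryl on the carbonyl side) | OC(=O)[C@@H](C1=CC(OC)=CC(=O)/C1=C\c1cc(OC)cc(OC)c1)[C@@H](C1=CC(OC)=CC(=O)/C1=C\c1cc(OC)cc(OC)c1)C(=O)O | intermediate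
12 | (2R,3S)-2-[(2S,3S)-3-(3,5-dimethoxyphenyl)-6-methoxy-2-(4-methoxyphenyl)-2,3-dihydro-1-benzofuran-4-yl]-3-[(2R,3R)-3-(3,5-dimethoxyphenyl)-6-methoxy-2-(4-methoxyphenyl)-2,3-dihydro-1-benzofuran-4-yl]butanedioic acid (meso) | OC(=O)[C@@H](c1cc(OC)cc2c1[C@H](c1cc(OC)cc(OC)c1)[C@@H](c1ccc(OC)cc1)O2)[C@@H](c1cc(OC)cc2c1[C@@H](c1cc(OC)cc(OC)c1)[C@H](c1ccc(OC)cc1)O2)C(=O)O | intermediate
13 | (2R,3S)-butane-1,4-diol carrying at C2 and C3 the same two trans-dihydrobenzofuran-4-yl groups as 12 (meso) | OC[C@@H](c1cc(OC)cc2c1[C@H](c1cc(OC)cc(OC)c1)[C@@H](c1ccc(OC)cc1)O2)[C@@H](c1cc(OC)cc2c1[C@@H](c1cc(OC)cc(OC)c1)[C@H](c1ccc(OC)cc1)O2)CO | intermediate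
14 | tetrabromide of 13: Br at C5 of each benzofuran and at C2 of each 3,5-dimethoxyphenyl ring, configuration unchanged (meso) | OC[C@@H](c1c(Br)c(OC)cc2c1[C@H](c1c(Br)c(OC)cc(OC)c1)[C@@H](c1ccc(OC)cc1)O2)[C@@H](c1c(Br)c(OC)cc2c1[C@@H](c1c(Br)c(OC)cc(OC)c1)[C@H](c1ccc(OC)cc1)O2)CO | intermediate
15 | (2R,3S)-2,3-diarylbutanedial, aryl groups as in 14 (meso) | O=C[C@@H](c1c(Br)c(OC)cc2c1[C@H](c1c(Br)c(OC)cc(OC)c1)[C@@H](c1ccc(OC)cc1)O2)[C@@H](c1c(Br)c(OC)cc2c1[C@@H](c1c(Br)c(OC)cc(OC)c1)[C@H](c1ccc(OC)cc1)O2)C=O | intermediate
16 | (4-bromophenoxy)(tert-butyl)dimethylsilane | CC(C)(C)[Si](C)(C)Oc1ccc(Br)cc1 | starting material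
17 | (2R,3S)-1,4-bis[4-(tert-butyldimethylsilyloxy)phenyl]-2,3-diarylbutane-1,4-diol, aryl groups as in 14 (carbinol epimers) | CC(C)(C)[Si](C)(C)Oc1ccc(cc1)C(O)[C@@H](c1c(Br)c(OC)cc2c1[C@H](c1c(Br)c(OC)cc(OC)c1)[C@@H](c1ccc(OC)cc1)O2)[C@@H](c1c(Br)c(OC)cc2c1[C@@H](c1c(Br)c(OC)cc(OC)c1)[C@H](c1ccc(OC)cc1)O2)C(O)c1ccc(O[Si](C)(C)C(C)(C)C)cc1 | intermediate
18 | (2R,3S)-1,4-bis(4-hydroxyphenyl)-2,3-diarylbutane-1,4-diol, aryl groups as in 14 (carbinol epimers) | Oc1ccc(cc1)C(O)[C@@H](c1c(Br)c(OC)cc2c1[C@H](c1c(Br)c(OC)cc(OC)c1)[C@@H](c1ccc(OC)cc1)O2)[C@@H](c1c(Br)c(OC)cc2c1[C@@H](c1c(Br)c(OC)cc(OC)c1)[C@H](c1ccc(OC)cc1)O2)C(O)c1ccc(O)cc1 | intermediate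
19 | meso bis(para-quinone methide): 4,4'-[(2R,3S)-2,3-diarylbutane-1,4-diylidene]bis(cyclohexa-2,5-dien-1-one), aryl groups as in 14 | O=C1C=CC(C=C1)=C[C@@H](c1c(Br)c(OC)cc2c1[C@H](c1c(Br)c(OC)cc(OC)c1)[C@@H](c1ccc(OC)cc1)O2)[C@@H](c1c(Br)c(OC)cc2c1[C@@H](c1c(Br)c(OC)cc(OC)c1)[C@H](c1ccc(OC)cc1)O2)C=C1C=CC(=O)C=C1 | intermediate
20 | tetrabromo octamethyl ether of the target, both methine 4-hydroxyphenyl groups free; Br at C5 of each benzofuran ring and, on each ring B, at the carbon ortho to the furan-bonded carbon and meta to the methine-bonded carbon | Oc1ccc([C@@H]2c3c(OC)cc(OC)c(Br)c3[C@@H]3c4c(cc(OC)c(Br)c4[C@H]4[C@H](c5ccc(O)cc5)c5c(OC)cc(OC)c(Br)c5[C@H]5c6c(cc(OC)c(Br)c6[C@H]24)O[C@@H]5c2ccc(OC)cc2)O[C@H]3c2ccc(OC)cc2)cc1 | intermediate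
21 | octamethyl ether of the target (all ring B, ring C and 2-aryl oxygens methylated), both methine 4-hydroxyphenyl groups free | Oc1ccc([C@@H]2c3c(OC)cc(OC)cc3[C@@H]3c4c(cc(OC)cc4[C@H]4[C@H](c5ccc(O)cc5)c5c(OC)cc(OC)cc5[C@H]5c6c(cc(OC)cc6[C@H]24)O[C@@H]5c2ccc(OC)cc2)O[C@H]3c2ccc(OC)cc2)cc1 | intermediate
22 | CNP0224452.2 | Oc1ccc([C@@H]2c3c(O)cc(O)cc3[C@@H]3c4c(cc(O)cc4[C@H]4[C@H](c5ccc(O)cc5)c5c(O)cc(O)cc5[C@H]5c6c(cc(O)cc6[C@H]24)O[C@@H]5c2ccc(O)cc2)O[C@H]3c2ccc(O)cc2)cc1 | target

Total step count: 12. Longest linear sequence: 11 (steps 1 to 3 and 5 to 12; step 4 makes the sulfonium salt).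

Steps most likely to fail

Step 10. The catalyst may fail to tell the two enantiotopic termini or the two methide faces apart, above all in the second closure, where it works against the local preference; the Ci-symmetric diastereomer or material of low enantiomeric purity would result.

Step 5. Facial selectivity of the ylide addition relative to the central stereocentres may be poor, because the A(1,3) bias that fixes the reactive rotamer is modest; diastereomers at the furan carbons would form beside the required meso acid. The fallback sets out from 12 as obtained (the mixture). DDQ (PhMe, 80 °C) dehydrogenates every diastereomer to the same meso bis(benzofuran) diacid F1, which erases the furan stereocentres. Hydrogenation over Rh/Al2O3 (rhodium on alumina) or Pd/C under pressure then delivers both hydrogens to each furan from the face not covered by the other half of the molecule. This should give the all-cis bis(dihydrobenzofuran) diacid F2, with each ring B on the face of the central C–C bond. Brief treatment with CF3CO2H epimerises C2 through the 4-methoxybenzylic cation to the trans isomer, and the route is rejoined at 12.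

Step 2. Acylation may enter the carbon between the two methoxy groups, or stall after one acyl group, because the required position lies beside the bulky central carbon. The fallback fixes the regiochemistry before the central bond exists. It sets out from 1 and 3: SnCl4 in CH2Cl2 acylates the monomer ortho to its CH2 group, the usual site for 3,5-dimethoxyphenylacetates, to give the keto ester methyl 2-[2-(3,5-dimethoxybenzoyl)-3,5-dimethoxyphenyl]acetate F3. Oxidative enolate coupling (LiN(iPr)2, I2, then NaOMe equilibration) rejoins the route at 4, which BCl3 in CH2Cl2 demethylates to 5.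

Further compounds

F1 | step 5 | (2R,3S)-2,3-bis[3-(3,5-dimethoxyphenyl)-6-methoxy-2-(4-methoxyphenyl)-1-benzofuran-4-yl]butanedioic acid (meso) | OC(=O)[C@@H](c1cc(OC)cc2oc(-c3ccc(OC)cc3)c(-c3cc(OC)cc(OC)c3)c12)[C@@H](c1cc(OC)cc2oc(-c3ccc(OC)cc3)c(-c3cc(OC)cc(OC)c3)c12)C(=O)O
F2 | step 5 | (2R,3S)-2-[(2R,3S)-3-(3,5-dimethoxyphenyl)-6-methoxy-2-(4-methoxyphenyl)-2,3-dihydro-1-benzofuran-4-yl]-3-[(2S,3R)-3-(3,5-dimethoxyphenyl)-6-methoxy-2-(4-methoxyphenyl)-2,3-dihydro-1-benzofuran-4-yl]butanedioic acid (meso, both furans cis) | OC(=O)[C@@H](c1cc(OC)cc2c1[C@H](c1cc(OC)cc(OC)c1)[C@H](c1ccc(OC)cc1)O2)[C@@H](c1cc(OC)cc2c1[C@@H](c1cc(OC)cc(OC)c1)[C@@H](c1ccc(OC)cc1)O2)C(=O)O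
F3 | step 2 | methyl 2-[2-(3,5-dimethoxybenzoyl)-3,5-dimethoxyphenyl]acetate | COC(=O)Cc1cc(OC)cc(OC)c1C(=O)c1cc(OC)cc(OC)c1
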